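Watch what is missing.

| setting | cedar | flask |
|---|---|---|
| substrate | 40 mM | 20 mM |
| remark | run made earlier |  |
| time |  | 10 d |
cedar run (percent of the substrate charged)

| time / h | substrate / % | target / % |
|---|---|---|
| 6.00 | 21 | 31 |
| 12.0 | 7 | 36 |
| 20.0 | 9 | 38 |
| 25.0 | 7 | 42 |

(readings scatter by 1.5 percentage points)
- the state of affairs at 10 d: stopped, and by what, or still going (all of the substrate has reacted / it is still moving / forward and back rates have come level)
- conversion of substrate at 10 d
- amount of target at 10 d, in percent of the substrate charged
- what has gone from substrate into another species counts as reacted, even if it can come back
- the reaction counts as stopped when no species that holds the substrate changes by six tenths of a point or more over the second half of the time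

In the cedar run, substrate and target together come to 49.0% at 25.0 h, so the rest of the charge sits in an unread pool. From 12.0 h on, substrate averages 7.67% and target 38.7%, so the pool holds H = 7.00 parts for each part of substrate.

Ana made the forecast: “the reservoir drains through substrate into target”. For the flask at 10 d she says it is still moving, with conversion 98.8% and target 90%.

Ben reckons for himself, and differs: target also returns to substrate. At 6.00 h in the cedar run, substrate has fallen at 0.260 h⁻¹ and target has taken 39.2% of what went, so the forward constant k is 0.102 h⁻¹. From 12.0 h to 25.0 h, k acting on that substrate should bring 10 percentage points, but target gained 6 points. The shortfall, set against the target present, gives a back constant b of 0.00830 h⁻¹, and K = k/b, the equilibrium constant, is 12.3. Both are read through a scatter of 1.5 points on each reading.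

In Ben's reckoning, at rest there are K parts of target to one of substrate and H of pool. The level share, K over the sum of these parts, is 60.6% of the charge, with conversion 95.1%. The charge does not enter it, if first order holds at 20 mM. The gap to it closes at k/(one plus H) plus b, which is 0.0211 h⁻¹, a half-time of 1.37 d. At 10 d the gap is 0.2 points, but the second half still brings 2.3 points, so by the stop rule Ben too must say it is moving.

He grants Ana the early hours: at 6.00 h in the cedar run, back flow is 12.0% of forward flow.

The flask gives: forward and back rates have come level, with conversion 93.8% and target 54.1%.

    substrate ⇌ target (K = 8.70, k = 0.120 h⁻¹)
    substrate ⇌ isomer of the product (K = 3.00, k = 0.0440 h⁻¹)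
    substrate ⇌ third isomer (K = 0.370, k = 0.00200 h⁻¹)
    2 substrate → self-condensation product (k = 0.110 L mol⁻¹ h⁻¹)
    substrate ⇌ dormant form (K = 2.90, k = 0.180 h⁻¹)

In this flask, the largest change of any share over the second half of the time was 0.38 points. The level share L stands 6.5 points above the target of this flask, and 29 points below the forecast. The charge does not enter Ben's L, so he carries it unchanged to a neighbour flask with 50 mM of substrate, where it stands 7.4 points above the target that neighbour flask reaches at 10 d, which is 53.2%.

(All runs are calculated on assumed constants.)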